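**Strategy.** The cyclohexene is disconnected across C5–C6 and C8–C9 into a C6–C7–C8 but-2-ynyl unit and an acyclic aldehyde that carries C9, the quaternary C10 and C5. The key step exploits the 1,4-relation of the ring alkene C7=C8 and the isopropenyl alkene on C5, the signature of an ene reaction onto an allene, and the oxygenated carbon on C9, a Claisen carbonyl. A but-2-ynyl enol ether, whose C–O bond is a temporary tether, rearranges under gold catalysis to an allenyl aldehyde and cyclises through its 2-methylpropenyl group, giving the ring, both alkenes and the C9 aldehyde in one operation. C10 is set before, C9 after.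

Key step: step 7

Locants used below (target ring): C5 = CH bearing isopropenyl (its central carbon is C4), C6 = CH2, C7 = ring CH=, C8 = ring C(CH3)=, C9 = CH bearing the CH2O carbon C11, C10 = quaternary carbon bearing CH3 and the propanoic acid chain.

The enantiomer of amine 4 that gives the (R)-configured quaternary centre through the usual chair-like aza-ene transition state of chiral secondary enamines is chosen by trial.

Step 1
Reactants: 1 isobutyraldehyde; 2 2-(triphenylphosphoranylidene)propanal
Product: 3 (E)-2,4-dimethylpent-2-enal
Conditions: toluene, 90 °C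
Reagents that add atoms: none
Why: Wittig reaction of the stabilised formyl ylide with the aldehyde should give the (E)-trisubstituted enal.

Step 2
Reactants: 3 (E)-2,4-dimethylpent-2-enal; 4 1-phenylethylamine (enantiomer giving (R)-8 in step 3)
Product: 5 (1E,2E)-2,4-dimethyl-N-(1-phenylethyl)pent-2-en-1-imine
Conditions: MgSO4, CH2Cl2, rt
Reagents that add atoms: none
Why: Condensation of the aldehyde with the primary amine gives the conjugated imine, which can tautomerise to the chiral secondary dienamine needed in step 3.

Step 3
Reactants: 5 (1E,2E)-2,4-dimethyl-N-(1-phenylethyl)pent-2-en-1-imine; 6 methyl acrylate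
Product: 8 methyl (4R)-4-formyl-4,6-dimethylhept-5-enoate, via adduct imine 7 (not isolated)
Conditions: neat, 40 °C; then 10% aq. AcOH, THF, rt
Reagents that add atoms: water (O)
Why: Asymmetric Michael addition of a chiral imine through its secondary enamine tautomer: the dienamine should add to methyl acrylate at its α-carbon in a chair-like aza-ene transition state on the face away from the phenyl group, which with the chosen enantiomer of 4 creates the quaternary C10 as R, and mild acid hydrolysis then frees the aldehyde, which has no α-hydrogen and cannot reconjugate.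

Step 4
Reactants: 9 but-2-yn-1-ol; 10 paraformaldehyde
Product: 11 1-(chloromethoxy)but-2-yne
Conditions: HCl (g), CH2Cl2, 0 °C
Reagents that add atoms: hydrogen chloride (Cl)
Why: Chloromethylation of an alcohol with formaldehyde and hydrogen chloride is the standard route to chloromethyl ethers.

Step 5
Reactants: 11 1-(chloromethoxy)but-2-yne; 12 triphenylphosphine
Product: 13 [(but-2-yn-1-yloxy)methyl]triphenylphosphonium chloride
Conditions: toluene, 60 °C
Reagents that add atoms: none
Why: SN2 quaternisation of triphenylphosphine by the reactive α-chloro ether gives the alkoxymethylphosphonium salt.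

Step 6
Reactants: 8 methyl (4R)-4-formyl-4,6-dimethylhept-5-enoate; 13 [(but-2-yn-1-yloxy)methyl]triphenylphosphonium chloride
Product: 14 methyl (4R)-4-[2-(but-2-yn-1-yloxy)ethenyl]-4,6-dimethylhept-5-enoate (E/Z mixture)
Conditions: KN(SiMe3)2, THF, −78 °C to rt
Reagents that add atoms: none
Why: Wittig alkoxymethylenation of the hindered aldehyde with the non-stabilised alkoxy ylide should give the propargyl enol ether (both alkene isomers serve in step 7) without touching the ester or C10.

Step 7
Reactants: 14 methyl (4R)-4-[2-(but-2-yn-1-yloxy)ethenyl]-4,6-dimethylhept-5-enoate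
Product: 16 methyl 3-[(1R,6R)-2-formyl-1,3-dimethyl-6-(prop-1-en-2-yl)cyclohex-3-en-1-yl]propanoate (both C2 epimers), via allenyl aldehyde 15 (not isolated)
Conditions: Ph3PAuNTf2 (5 mol %), CH2Cl2, 0 °C to rt
Reagents that add atoms: none
Why: Proposed new method: cationic monovalent gold activates the alkyne of 14, the enol ether carbon C9 attacks C8 and the cyclic oxonium intermediate fragments, which is a gold-catalysed propargyl Claisen (Saucy–Marbet) rearrangement and gives allenyl aldehyde 15 with the C8–C9 bond; the same catalyst then activates the 1,1-disubstituted allene, C5 of the trisubstituted alkene attacks the unsubstituted allene terminus C6, the tertiary cation at C4 loses a methyl proton to leave the isopropenyl group and protodeauration of the ring vinylgold leaves the C7=C8 alkene. The closest known reactions are the gold-catalysed propargyl Claisen rearrangement of propargyl vinyl ethers and the gold-catalysed cycloisomerisation of ene-allenes (a formal Alder-ene reaction), here joined in one flask. The six-membered ring closes in the 6-endo mode at the allene terminus, since attack at the inner allene carbon C8 would need a four-membered ring. C5 is set relative to the existing C10 in a chair-like transition state in which the methyl group of C10 lies inside, next to the reacting alkene, and the ester chain points away from the forming ring, which places isopropenyl cis to methyl; because methyl and the chain differ little in size this preference is expected to be modest, and C9 is formed without control and is set in step 8. The step needs the alkene to outrun attack of the aldehyde oxygen on the activated allene and allene–alkene [2+2] addition, which the electron-rich trisubstituted alkene held close to the allene by the quaternary carbon (Thorpe–Ingold effect) should secure.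

Step 8
Reactants: 16 methyl 3-[(1R,6R)-2-formyl-1,3-dimethyl-6-(prop-1-en-2-yl)cyclohex-3-en-1-yl]propanoate
Product: 19 methyl 3-[(1R,2R,6R)-2-(hydroxymethyl)-1,3-dimethyl-6-(prop-1-en-2-yl)cyclohex-3-en-1-yl]propanoate, via potassium dienolate 17 (not isolated), via 2R aldehyde 18 (not isolated)
Conditions: KN(SiMe3)2, THF, −78 °C; AcOH, −78 °C; then NaBH4, MeOH, −78 to −20 °C
Reagents that add atoms: none
Why: Deprotonation at the doubly activated C9 gives one dienolate from both epimers, kinetic α-protonation from the face opposite the pseudo-axial methyl group on C10 (deconjugative protonation, as used for drimane esters) should set C9 as R and keep the C7=C8 alkene, and NaBH4 reduces the aldehyde before it can epimerise or conjugate.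

Step 9
Reactants: 19 methyl 3-[(1R,2R,6R)-2-(hydroxymethyl)-1,3-dimethyl-6-(prop-1-en-2-yl)cyclohex-3-en-1-yl]propanoate; 20 umbelliferone (7-hydroxycoumarin)
Product: 21 methyl 3-[(1R,2R,6R)-1,3-dimethyl-2-{[(2-oxo-2H-chromen-7-yl)oxy]methyl}-6-(prop-1-en-2-yl)cyclohex-3-en-1-yl]propanoate
Conditions: PPh3, DIAD, THF, 0 °C to rt
Reagents that add atoms: none
Why: Mitsunobu etherification of the primary alcohol with the acidic phenol of umbelliferone should form the aryl ether without touching the stereocentres.

Step 10
Reactants: 21 methyl 3-[(1R,2R,6R)-1,3-dimethyl-2-{[(2-oxo-2H-chromen-7-yl)oxy]methyl}-6-(prop-1-en-2-yl)cyclohex-3-en-1-yl]propanoate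
Product: 22 3-[(1R,2R,6R)-1,3-dimethyl-2-{[(2-oxo-2H-chromen-7-yl)oxy]methyl}-6-(prop-1-en-2-yl)cyclohex-3-en-1-yl]propanoic acid (target)
Conditions: LiOH, THF–H2O, rt; then 1 M HCl to pH 3
Reagents that add atoms: lithium hydroxide ([Li+].[OH-])
Why: Saponification of the methyl ester should give the acid, and any coumarin lactone opened by hydroxide recloses on acidification.

**Compound list**

1 | isobutyraldehyde | CC(C)C=O | starting material
2 | 2-(triphenylphosphoranylidene)propanal | CC(C=O)=P(c1ccccc1)(c1ccccc1)c1ccccc1 | starting material
3 | (E)-2,4-dimethylpent-2-enal | CC(C)/C=C(\C)C=O | intermediate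
4 | 1-phenylethylamine (one enantiomer; the SMILES of 4, 5 and 7 omit its configuration) | CC(N)c1ccccc1 | starting material
5 | (1E,2E)-2,4-dimethyl-N-(1-phenylethyl)pent-2-en-1-imine | CC(/N=C/C(C)=C/C(C)C)c1ccccc1 | intermediate
6 | methyl acrylate | C=CC(=O)OC | starting material
7 | methyl (4R)-4,6-dimethyl-4-{(E)-[(1-phenylethyl)imino]methyl}hept-5-enoate (adduct imine, not isolated) | CC(/N=C/[C@](C)(CCC(=O)OC)C=C(C)C)c1ccccc1 | intermediate
8 | methyl (4R)-4-formyl-4,6-dimethylhept-5-enoate | O=C[C@](C)(CCC(=O)OC)C=C(C)C | intermediate
9 | but-2-yn-1-ol | CC#CCO | starting material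
10 | paraformaldehyde (formaldehyde unit) | C=O | starting material
11 | 1-(chloromethoxy)but-2-yne | CC#CCOCCl | intermediate
12 | triphenylphosphine | c1ccc(cc1)P(c1ccccc1)c1ccccc1 | starting material
13 | [(but-2-yn-1-yloxy)methyl]triphenylphosphonium chloride | CC#CCOC[P+](c1ccccc1)(c1ccccc1)c1ccccc1.[Cl-] | intermediate
14 | methyl (4R)-4-[2-(but-2-yn-1-yloxy)ethenyl]-4,6-dimethylhept-5-enoate (E/Z mixture) | CC#CCOC=C[C@](C)(CCC(=O)OC)C=C(C)C | intermediate
15 | methyl (4R)-4,6-dimethyl-4-(3-methyl-1-oxopenta-3,4-dien-2-yl)hept-5-enoate (allenyl aldehyde, both epimers, not isolated) | O=CC(C(C)=C=C)[C@](C)(CCC(=O)OC)C=C(C)C | intermediate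
16 | methyl 3-[(1R,6R)-2-formyl-1,3-dimethyl-6-(prop-1-en-2-yl)cyclohex-3-en-1-yl]propanoate (both C2 epimers) | C=C(C)[C@H]1CC=C(C)C(C=O)[C@]1(C)CCC(=O)OC | intermediate
17 | potassium dienolate of 16 (not isolated) | C=C(C)[C@H]1CC=C(C)C(=C[O-])[C@]1(C)CCC(=O)OC.[K+] | intermediate
18 | methyl 3-[(1R,2R,6R)-2-formyl-1,3-dimethyl-6-(prop-1-en-2-yl)cyclohex-3-en-1-yl]propanoate (not isolated) | C=C(C)[C@H]1CC=C(C)[C@@H](C=O)[C@]1(C)CCC(=O)OC | intermediate
19 | methyl 3-[(1R,2R,6R)-2-(hydroxymethyl)-1,3-dimethyl-6-(prop-1-en-2-yl)cyclohex-3-en-1-yl]propanoate | C=C(C)[C@H]1CC=C(C)[C@@H](CO)[C@]1(C)CCC(=O)OC | intermediate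
20 | umbelliferone (7-hydroxycoumarin) | O=c1ccc2ccc(O)cc2o1 | starting material
21 | methyl 3-[(1R,2R,6R)-1,3-dimethyl-2-{[(2-oxo-2H-chromen-7-yl)oxy]methyl}-6-(prop-1-en-2-yl)cyclohex-3-en-1-yl]propanoate | C=C(C)[C@H]1CC=C(C)[C@@H](COc2ccc3ccc(=O)oc3c2)[C@]1(C)CCC(=O)OC | intermediate
22 | 3-[(1R,2R,6R)-1,3-dimethyl-2-{[(2-oxo-2H-chromen-7-yl)oxy]methyl}-6-(prop-1-en-2-yl)cyclohex-3-en-1-yl]propanoic acid | C=C(C)[C@H]1CC=C(C)[C@@H](COc2ccc3ccc(=O)oc3c2)[C@]1(C)CCC(=O)O | target

**Step count.** Total: 10 steps. Longest linear sequence: 8 steps (steps 1, 2, 3, 6, 7, 8, 9, 10); steps 4 and 5 prepare the phosphonium salt.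

**Steps most likely to fail**

Step 7 (proposed new method). After the rearrangement the allenyl aldehyde may be diverted, by attack of the carbonyl oxygen on the gold-activated allene or by isomerisation to a conjugated dienal, before the alkene closes the ring. The closure may also show little facial preference at C5, since the two groups on C10 that decide it (methyl and the ester chain) are close in size. The fallback uses two separate, known pericyclic reactions and sets out from 14. Heating in o-xylene at 140 °C (thermal Saucy–Marbet rearrangement) should give the allenyl aldehyde 15, which is isolated. A thermal intramolecular ene reaction of the allene with the trisubstituted alkene (1,2-dichlorobenzene, about 190 °C, no metal and no cationic intermediate for the carbonyl oxygen to intercept) should then close the ring and return to the route at 16. This addresses the diversion but not the facial preference at C5. No new compound arises (F0).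

Step 3. The dienamine may add slowly, react through its terminal carbon or as a diene, or discriminate poorly between its faces, so that 8 is formed with low enantiomeric purity. The fallback replaces induction by resolution and sets out from 3. Base-catalysed deconjugative Michael addition of the dienolate to methyl acrylate (KOC(CH3)3 cat., THF–t-BuOH) should give racemic methyl 4-formyl-4,6-dimethylhept-5-enoate F1. Acetalisation with (R,R)-hydrobenzoin (TsOH, benzene, water removal) should give the two diastereomeric dioxolanes, the (4R) acetal F2 and the (4S) acetal F3, which are separated by chromatography or crystallisation. Hydrolysis of F2 (aq. HCl, THF) returns to the route at 8.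

Step 9. Displacement of the oxyphosphonium intermediate at the hindered primary carbon next to C9 and the quaternary C10 may be slow, leaving alcohol unreacted or giving alkylated hydrazide. The fallback sets out from 19. Triflation (Tf2O, 2,6-lutidine, CH2Cl2, −78 °C) should give the triflate F4, methyl 3-[(1R,2R,6R)-1,3-dimethyl-6-(prop-1-en-2-yl)-2-{[(trifluoromethanesulfonyl)oxy]methyl}cyclohex-3-en-1-yl]propanoate. Displacement with the caesium salt of umbelliferone 20 (Cs2CO3, DMF, rt) returns to the route at 21.

Further compounds
F0 | step 7 | none | none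
F1 | step 3 | racemic methyl 4-formyl-4,6-dimethylhept-5-enoate | O=CC(C)(CCC(=O)OC)C=C(C)C
F2 | step 3 | methyl (4R)-4-[(4R,5R)-4,5-diphenyl-1,3-dioxolan-2-yl]-4,6-dimethylhept-5-enoate | COC(=O)CC[C@](C)(C=C(C)C)C1O[C@H](c2ccccc2)[C@@H](c2ccccc2)O1
F3 | step 3 | methyl (4S)-4-[(4R,5R)-4,5-diphenyl-1,3-dioxolan-2-yl]-4,6-dimethylhept-5-enoate | COC(=O)CC[C@@](C)(C=C(C)C)C1O[C@H](c2ccccc2)[C@@H](c2ccccc2)O1
F4 | step 9 | methyl 3-[(1R,2R,6R)-1,3-dimethyl-6-(prop-1-en-2-yl)-2-{[(trifluoromethanesulfonyl)oxy]methyl}cyclohex-3-en-1-yl]propanoate | C=C(C)[C@H]1CC=C(C)[C@@H](COS(=O)(=O)C(F)(F)F)[C@]1(C)CCC(=O)OC
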